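Substrate cannot become target without first passing through the intermediate, so I kept a ledger of the substrate. It is the limiting reagent for target in the asked flasks, where first nucleophile is charged at 1.20 equiv or 2.40 equiv.

| flask | substrate | first nucleophile | second nucleophile | remark | time |
|---|---|---|---|---|---|
| red | 0.22 M | 1.2 equiv | 1 equiv | run made earlier |  |
| west | 0.80 M | 1.20 equiv | 0.670 equiv |  | 30 h |
| north-east | 0.20 M | 1.20 equiv | 1.00 equiv |  | 30 h |
| north | 0.60 M | 2.40 equiv | 1.00 equiv |  | 30 h |
| south-west | 0.60 M | 1.20 equiv | 2.00 equiv |  | 30 h |
| east | 0.40 M | 1.20 equiv | 2.00 equiv |  | 30 h |

red run (percent of the substrate charged)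

| time / h | target / % |
|---|---|
| 0.500 | 1.0 |
| 0.833 | 2.2 |
| 1.33 | 5.2 |
| 2.00 | 7.9 |
| 4.00 | 16.8 |
| 6.00 | 23.7 |

(readings scatter by 0.3 percentage points)

- what may be going on: intermediate -> solvolysis product; substrate -> intermediate; first nucleophile + intermediate -> target; second nucleophile + intermediate -> other capture product

* ranking by amount of target, in percent of the substrate charged, from high to low, at 30 h (west / north-east / north / south-west / east)
* the amount of target, in percent of the substrate charged of the flask you put first, at 30 h
* the amount of target, in percent of the substrate charged of the flask you put last, at 30 h

The first entry was substrate still unreacted. The red run made target at 0.0488 h⁻¹ of the charge between 0.833 h and 2.00 h, but at 0.0345 h⁻¹ between 4.00 h and 6.00 h, which is slower. I read that fall as the decay of the substrate, which gave 0.0970 h⁻¹ and a half-life of 7.14 h. So 30 h counted 4.20 half-lives. That step has no partner in its equation, so I booked 5.45 % to this entry for each flask.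

The second entry was target. At 5.00 h in the red run, I estimated from that reading that substrate was feeding the intermediate at 0.0597 h⁻¹. Target took 0.0345 h⁻¹ of that, an estimated share of 0.578, and I reckoned [first nucleophile] then at 0.219 M. From these I got 0.160 M as the break-even concentration, the [first nucleophile] at which capture to target runs as fast as the other exits of the intermediate together. With those other exits held fixed, the share to target is then [first nucleophile] divided by the sum of [first nucleophile] and this concentration.

The last entry took the remainder. I booked it as solvolysis product, an assumption, and so held the break-even concentration constant from flask to flask. Using [first nucleophile] at mid-course, I reckoned 1.18 M and 83.3 % target for north, and 0.183 M and 50.4 % for north-east. I ranked the flasks by charged [first nucleophile], with north highest and north-east lowest.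

The forecast gave north > west > north-east > south-west > east, with 74 % for its first flask and 46 % for its last, and it remarked of the other exits that “one run cannot split these”. My order and numbers differ from these.

The flasks came out as north > west > south-west > east > north-east, with north at 80.8 % and north-east at 48.2 %.

    intermediate → solvolysis product (k = 0.0150 min⁻¹)
    substrate → intermediate (k = 0.00160 min⁻¹)
    first nucleophile + intermediate → target (k = 0.0890 M⁻¹ min⁻¹)
    second nucleophile + intermediate → other capture product (k = 0.00440 M⁻¹ min⁻¹)

At 30.0 h, north-east held 43.3 % solvolysis product against 2.51 % other capture product. I took the break-even concentration of 0.160 M to the neighbouring flask, which is north-east with 0.300 equiv of first nucleophile. There [first nucleophile] starts at 0.0600 M and I reckoned it at 0.0343 M at mid-course, so the ledger books 16.7 % to target. That flask gave 17.3 %.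

All runs were generated by integration with made-up constants; noise was put on by code.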